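The numbers of this flask were chosen freely; the flask was simulated.

- A small charge of Z, 2.16 M, meets a larger one of D, 2.4 M, and Z also decays on its own.

D 2.4 M; Z 2.16 M; time 30 h

    D + Z → Q + J (k1 = 0.0011 L mol⁻¹ s⁻¹)
    J + Z → Q + G (k2 = 6.3 × 10⁻⁴ L mol⁻¹ s⁻¹)
    G + Z → Q + E (k3 = 6.0 × 10⁻⁴ L mol⁻¹ s⁻¹)
    Z → L (k4 = 0.0024 s⁻¹)

- at 30 h, what has stopped the reaction, if anything has (it is still moving / all of D has reacted / Z has run out first)
- amount of G at 30 h, in percent of the D charged
- amount of J at 30 h, in percent of the D charged

- the reaction counts as stopped when no species that holds the D changes by six tenths of a point or more over the second half of the time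
- run time (flask): 30 h

- At the start, two rates consume Z: its own decay, 0.0024 s⁻¹, and its capture by D, 0.00264 s⁻¹. J and G start at zero, so their steps take no Z at first.
- I hold both rates at their starting values. Then c_Z falls exponentially with a half-life of 2.29 min, far shorter than the 30 h of the run. So I expect Z to be the limiting reagent, with D left over.
- The time integral of c_Z is then the charge of Z over the sum of those two rates, taken per unit of c_Z.
- The reach, the first step's constant times that integral, is 0.471.
- c_D falls as the exponential of minus the reach, which leaves 62.4% of D.
- The consecutive steps run on the same reach, scaled by their constants. I get 32.6% of J and 4.57% of G.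
- The forecast says Z has run out first, with 33.6% of J and 5% of G, reasoning that “that exposure sets the split”.
- The flask gives: Z has run out first, with 33.6% of J, 4.96% of G and 61% of D left. Z stands at 0% of its charge at 3.00 h.
- The D left in this flask corresponds to a reach of 0.495, above my 0.471.
- At the start, Z goes to L at 0.91 of its rate through step one. At 30.0 h, L and Q stand at 1.08 M and 1.08 M, each half of the Z charged.
- In the neighbour flask with 0.60 M of D, the reach is 0.776, so I expect 46.0% of D left and 42.4% of J. That flask gives 45% and 42.9%.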